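**Assumption:** the target has no stereogenic element (no stereocentre, and each aryl–indole axis carries two identical ortho methoxy groups), so it is one achiral compound and no stereocontrol is needed.

**Retrosynthetic overview**
1. Target 15 ⇐ benzyl ether 14 (hydrogenolysis) ⇐ N-silyl compound 13 (desilylation).
2. 13 ⇐ aryl iodide 10 + free (N–H) 5-(benzyloxy)indole 11, by the proposed C3-selective palladium-catalysed coupling of the N-magnesiated indole (new step, second aryl–indole bond).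
3. 10 ⇐ 8 by directed lithiation/iodination of the last C–H of the central ring.
4. 8 ⇐ 1,2,4,5-tetramethoxybenzene 5 (lithiation, zincation) + 3-bromoindole 4 by Negishi coupling (first aryl–indole bond); 4 ⇐ 5-methoxyindole 1.
5. No ring is built: the central ring and both indoles are bought intact and joined in the order methoxyindole–central ring, then central ring–oxygenated indole.

**Route**

Step 1
Reactants: 1 5-methoxy-1H-indole
Product: 3 5-methoxy-1-(triisopropylsilyl)-1H-indole, via sodium 5-methoxyindol-1-ide 2 (not isolated)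
Conditions: NaH (1.2 equiv), THF, 0 °C; then TIPSCl (1.1 equiv), 0 °C to rt
Reagents that add atoms: triisopropylsilyl chloride (TIPSCl), CC(C)[Si](Cl)(C(C)C)C(C)C
Why: N-deprotonation followed by N-silylation is standard; the bulky silyl group shields N and C2 in the later organometallic steps.

Step 2
Reactants: 3 5-methoxy-1-(triisopropylsilyl)-1H-indole
Product: 4 3-bromo-5-methoxy-1-(triisopropylsilyl)-1H-indole
Conditions: NBS (1.05 equiv), THF, −78 °C to rt
Reagents that add atoms: N-bromosuccinimide (NBS), O=C1CCC(=O)N1Br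
Why: Electrophilic aromatic bromination of an N-silylindole occurs selectively at C3, the most nucleophilic position.

Step 3
Reactants: 5 1,2,4,5-tetramethoxybenzene; 4 3-bromo-5-methoxy-1-(triisopropylsilyl)-1H-indole
Product: 8 5-methoxy-3-(2,3,5,6-tetramethoxyphenyl)-1-(triisopropylsilyl)-1H-indole, via (2,3,5,6-tetramethoxyphenyl)lithium 6 (not isolated), via (2,3,5,6-tetramethoxyphenyl)zinc chloride 7 (not isolated)
Conditions: 5 (1.5 equiv), n-BuLi (1.5 equiv), THF, 0 °C to rt; ZnCl2 (1.6 equiv), 0 °C to rt; then 4 (1.0 equiv), Pd(OAc)2 (3 mol%), SPhos (6 mol%), THF, 65 °C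
Reagents that add atoms: none
Why: Directed ortho-lithiation between two methoxy groups is mono-selective, and Negishi coupling of the derived di-ortho-substituted arylzinc with a heteroaryl bromide is reliable with Pd(OAc)2 and SPhos (2-dicyclohexylphosphino-2',6'-dimethoxybiphenyl).

Step 4
Reactants: 8 5-methoxy-3-(2,3,5,6-tetramethoxyphenyl)-1-(triisopropylsilyl)-1H-indole
Product: 10 3-(4-iodo-2,3,5,6-tetramethoxyphenyl)-5-methoxy-1-(triisopropylsilyl)-1H-indole, via para-lithiated aryllithium 9 (not isolated)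
Conditions: n-BuLi (1.3 equiv), TMEDA (1.3 equiv), THF, 0 °C; then I2 (1.5 equiv), −78 °C to rt; aq. Na2S2O3 work-up
Reagents that add atoms: iodine, II
Why: Directed ortho-metalation picks the one C–H flanked by two methoxy groups (indole C2 is shielded by the N-silyl group and the 3-aryl group), and iodine traps the aryllithium.

Step 5
Reactants: 10 3-(4-iodo-2,3,5,6-tetramethoxyphenyl)-5-methoxy-1-(triisopropylsilyl)-1H-indole; 11 5-(benzyloxy)-1H-indole
Product: 13 5-(benzyloxy)-3-[2,3,5,6-tetramethoxy-4-(5-methoxy-1-(triisopropylsilyl)-1H-indol-3-yl)phenyl]-1H-indole, via [5-(benzyloxy)indol-1-yl]magnesium chloride 12 (not isolated)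
Conditions: 11 (2.6 equiv), MeMgCl (2.5 equiv), TMEDA (2.5 equiv), 1,4-dioxane/THF, rt; then 10 (1.0 equiv), Pd(OAc)2 (5 mol%), SPhos (10 mol%), 90 °C; aq. NH4Cl work-up
Reagents that add atoms: none
Why: Proposed new method: C3-selective palladium-catalysed cross-coupling of an N-magnesiated free (N–H) indole with a di-ortho-methoxy, fully substituted aryl iodide. Zerovalent palladium bearing SPhos inserts into the hindered C–I bond, and the electrophilic divalent arylpalladium iodide is attacked by C3 of the magnesium indolide, which behaves as a metallo-enamine. The tight, TMEDA-capped N–Mg bond suppresses N-arylation, and the bulk of both partners disfavours the C3-to-C2 palladium shift. A second indolide removes the C3 proton and reductive elimination forms the tri-ortho-substituted aryl–indole bond. The closest known reaction type is the palladium-catalysed C3–H arylation of indolylmagnesium salts with unhindered aryl halides, which has not been shown for 2,6-disubstituted, fully substituted aryl halides, combined with Negishi/Kumada couplings of hindered aryl halides using dialkylbiarylphosphines.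

Step 6
Reactants: 13 5-(benzyloxy)-3-[2,3,5,6-tetramethoxy-4-(5-methoxy-1-(triisopropylsilyl)-1H-indol-3-yl)phenyl]-1H-indole
Product: 14 5-(benzyloxy)-3-[2,3,5,6-tetramethoxy-4-(5-methoxy-1H-indol-3-yl)phenyl]-1H-indole
Conditions: TBAF (1.5 equiv), THF, 0 °C to rt; aqueous work-up
Reagents that add atoms: none
Why: Fluoride-mediated N-desilylation is fast and leaves the benzyl and methyl ethers untouched.

Step 7
Reactants: 14 5-(benzyloxy)-3-[2,3,5,6-tetramethoxy-4-(5-methoxy-1H-indol-3-yl)phenyl]-1H-indole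
Product: 15 3-[2,3,5,6-tetramethoxy-4-(5-methoxy-1H-indol-3-yl)phenyl]-1H-indol-5-ol (target)
Conditions: H2 (1 atm), 10% Pd/C, EtOAc/MeOH, rt; work-up under N2
Reagents that add atoms: none
Why: Catalytic hydrogenolysis cleaves only the benzylic C–O bond, because aryl methyl ethers and indole rings are inert at 1 atm and rt, and it frees the single phenol that distinguishes the two indoles.

**Compound list**
1 | 5-methoxy-1H-indole | COc1ccc2[nH]ccc2c1 | starting material
2 | sodium 5-methoxyindol-1-ide | COc1ccc2c(c1)cc[n-]2.[Na+] | intermediate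
3 | 5-methoxy-1-(triisopropylsilyl)-1H-indole | COc1ccc2c(c1)ccn2[Si](C(C)C)(C(C)C)C(C)C | intermediate
4 | 3-bromo-5-methoxy-1-(triisopropylsilyl)-1H-indole | COc1ccc2c(c1)c(Br)cn2[Si](C(C)C)(C(C)C)C(C)C | intermediate
5 | 1,2,4,5-tetramethoxybenzene | COc1cc(OC)c(OC)cc1OC | starting material
6 | (2,3,5,6-tetramethoxyphenyl)lithium | [Li]c1c(OC)c(OC)cc(OC)c1OC | intermediate
7 | (2,3,5,6-tetramethoxyphenyl)zinc chloride | Cl[Zn]c1c(OC)c(OC)cc(OC)c1OC | intermediate
8 | 5-methoxy-3-(2,3,5,6-tetramethoxyphenyl)-1-(triisopropylsilyl)-1H-indole | COc1ccc2c(c1)c(cn2[Si](C(C)C)(C(C)C)C(C)C)-c1c(OC)c(OC)cc(OC)c1OC | intermediate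
9 | [2,3,5,6-tetramethoxy-4-(5-methoxy-1-(triisopropylsilyl)-1H-indol-3-yl)phenyl]lithium | [Li]c1c(OC)c(OC)c(-c2cn([Si](C(C)C)(C(C)C)C(C)C)c3ccc(OC)cc23)c(OC)c1OC | intermediate
10 | 3-(4-iodo-2,3,5,6-tetramethoxyphenyl)-5-methoxy-1-(triisopropylsilyl)-1H-indole | COc1ccc2c(c1)c(cn2[Si](C(C)C)(C(C)C)C(C)C)-c1c(OC)c(OC)c(I)c(OC)c1OC | intermediate
11 | 5-(benzyloxy)-1H-indole | C(Oc1ccc2[nH]ccc2c1)c1ccccc1 | starting material
12 | [5-(benzyloxy)indol-1-yl]magnesium chloride | Cl[Mg]n1ccc2cc(OCc3ccccc3)ccc21 | intermediate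
13 | 5-(benzyloxy)-3-[2,3,5,6-tetramethoxy-4-(5-methoxy-1-(triisopropylsilyl)-1H-indol-3-yl)phenyl]-1H-indole | COc1ccc2c(c1)c(cn2[Si](C(C)C)(C(C)C)C(C)C)-c1c(OC)c(OC)c(-c2c[nH]c3ccc(OCc4ccccc4)cc23)c(OC)c1OC | intermediate
14 | 5-(benzyloxy)-3-[2,3,5,6-tetramethoxy-4-(5-methoxy-1H-indol-3-yl)phenyl]-1H-indole | COc1ccc2[nH]cc(-c3c(OC)c(OC)c(-c4c[nH]c5ccc(OCc6ccccc6)cc45)c(OC)c3OC)c2c1 | intermediate
15 | 3-[2,3,5,6-tetramethoxy-4-(5-methoxy-1H-indol-3-yl)phenyl]-1H-indol-5-ol | COc1ccc2[nH]cc(-c3c(OC)c(OC)c(-c4c[nH]c5ccc(O)cc45)c(OC)c3OC)c2c1 | target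

**Totals**
Total step count: 7. Longest linear sequence: 7 (steps 1 to 7, from 5-methoxyindole 1).

**Three steps most likely to fail, with fallbacks**

Step 5 (proposed new coupling; risks are N- or C2-arylation and proto-deiodination of 10). The fallback uses known chemistry only, sets out from compound 8 (with commercial 11) and comes back to the route at compound 14. 5-(Benzyloxy)indole 11 is deprotonated with NaH to sodium 5-(benzyloxy)indol-1-ide F1 and silylated with TIPSCl to 5-(benzyloxy)-1-(triisopropylsilyl)-1H-indole F2. NBS in THF at −78 °C then gives 5-(benzyloxy)-3-bromo-1-(triisopropylsilyl)-1H-indole F3. Compound 8 is lithiated as in step 4 (n-BuLi, TMEDA, THF, 0 °C) to aryllithium 9, which ZnCl2 converts into [2,3,5,6-tetramethoxy-4-(5-methoxy-1-(triisopropylsilyl)-1H-indol-3-yl)phenyl]zinc chloride F4. Negishi coupling of F4 with F3 (Pd(OAc)2, SPhos, THF, 65 °C) gives 5-(benzyloxy)-3-[2,3,5,6-tetramethoxy-4-(5-methoxy-1-(triisopropylsilyl)-1H-indol-3-yl)phenyl]-1-(triisopropylsilyl)-1H-indole F5. TBAF in THF removes both silyl groups to give 14, and step 7 follows unchanged.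

Step 3 (Negishi coupling of a di-ortho-substituted arylzinc; risks are slow transmetalation and reduction of 4). The fallback replaces cross-coupling by carbonyl addition and reductive aromatisation, sets out from compound 5 (through aryllithium 6) and comes back at compound 8. Aryllithium 6 (2.2 equiv, from 5 and n-BuLi) is added at −78 °C to commercial 5-methoxyisatin F6. The first equivalent removes the N–H proton and the second adds to the C3 ketone, giving racemic dilithium 5-methoxy-3-oxido-2-oxo-3-(2,3,5,6-tetramethoxyphenyl)indolin-1-ide F7. Aqueous work-up gives racemic 3-hydroxy-5-methoxy-3-(2,3,5,6-tetramethoxyphenyl)indolin-2-one F8. BH3·THF at reflux reduces the lactam and removes the tertiary hydroxyl with aromatisation, giving 5-methoxy-3-(2,3,5,6-tetramethoxyphenyl)-1H-indole F9 and erasing the transient stereocentre. NaH converts F9 into sodium 5-methoxy-3-(2,3,5,6-tetramethoxyphenyl)indol-1-ide F10, and TIPSCl gives 8.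

Step 4 (site of deprotonation; risks are competing lithiation ortho to the indole methoxy group or N–Si attack). The fallback fixes the position of the metal by halogen–lithium exchange in place of C–H deprotonation, sets out from compounds 5 and 4 and comes back at aryllithium 9 (and so iodide 10). Compound 5 is brominated twice (Br2, 2.2 equiv, CH2Cl2, 0 °C to rt) to 1,4-dibromo-2,3,5,6-tetramethoxybenzene F11. Bromide 4 undergoes bromine–lithium exchange (n-BuLi, THF, −78 °C) to [5-methoxy-1-(triisopropylsilyl)-1H-indol-3-yl]lithium F12, and ZnCl2 converts this into [5-methoxy-1-(triisopropylsilyl)-1H-indol-3-yl]zinc chloride F13. Mono-Negishi coupling of F13 with excess F11 (3 equiv, the surplus recovered; Pd(OAc)2, SPhos, THF, 65 °C) gives 3-(4-bromo-2,3,5,6-tetramethoxyphenyl)-5-methoxy-1-(triisopropylsilyl)-1H-indole F14. Bromine–lithium exchange on F14 (n-BuLi, THF, −78 °C) gives 9 regiospecifically, and the iodine quench of step 4 gives 10.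

**Further compounds**
F1 | step 5 | sodium 5-(benzyloxy)indol-1-ide | [Na+].[n-]1ccc2cc(OCc3ccccc3)ccc21
F2 | step 5 | 5-(benzyloxy)-1-(triisopropylsilyl)-1H-indole | CC(C)[Si](C(C)C)(C(C)C)n1ccc2cc(OCc3ccccc3)ccc21
F3 | step 5 | 5-(benzyloxy)-3-bromo-1-(triisopropylsilyl)-1H-indole | CC(C)[Si](C(C)C)(C(C)C)n1cc(Br)c2cc(OCc3ccccc3)ccc21
F4 | step 5 | [2,3,5,6-tetramethoxy-4-(5-methoxy-1-(triisopropylsilyl)-1H-indol-3-yl)phenyl]zinc chloride | Cl[Zn]c1c(OC)c(OC)c(-c2cn([Si](C(C)C)(C(C)C)C(C)C)c3ccc(OC)cc23)c(OC)c1OC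
F5 | step 5 | 5-(benzyloxy)-3-[2,3,5,6-tetramethoxy-4-(5-methoxy-1-(triisopropylsilyl)-1H-indol-3-yl)phenyl]-1-(triisopropylsilyl)-1H-indole | COc1ccc2c(c1)c(cn2[Si](C(C)C)(C(C)C)C(C)C)-c1c(OC)c(OC)c(-c2cn([Si](C(C)C)(C(C)C)C(C)C)c3ccc(OCc4ccccc4)cc23)c(OC)c1OC
F6 | step 3 | 5-methoxyisatin (5-methoxyindoline-2,3-dione, purchased) | COc1ccc2NC(=O)C(=O)c2c1
F7 | step 3 | dilithium 5-methoxy-3-oxido-2-oxo-3-(2,3,5,6-tetramethoxyphenyl)indolin-1-ide (racemic) | COc1ccc2[N-]C(=O)C([O-])(c2c1)c1c(OC)c(OC)cc(OC)c1OC.[Li+].[Li+]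
F8 | step 3 | 3-hydroxy-5-methoxy-3-(2,3,5,6-tetramethoxyphenyl)indolin-2-one (racemic) | COc1ccc2NC(=O)C(O)(c2c1)c1c(OC)c(OC)cc(OC)c1OC
F9 | step 3 | 5-methoxy-3-(2,3,5,6-tetramethoxyphenyl)-1H-indole | COc1ccc2[nH]cc(-c3c(OC)c(OC)cc(OC)c3OC)c2c1
F10 | step 3 | sodium 5-methoxy-3-(2,3,5,6-tetramethoxyphenyl)indol-1-ide | COc1ccc2c(c1)c(c[n-]2)-c1c(OC)c(OC)cc(OC)c1OC.[Na+]
F11 | step 4 | 1,4-dibromo-2,3,5,6-tetramethoxybenzene | COc1c(OC)c(Br)c(OC)c(OC)c1Br
F12 | step 4 | [5-methoxy-1-(triisopropylsilyl)-1H-indol-3-yl]lithium | COc1ccc2c(c1)c([Li])cn2[Si](C(C)C)(C(C)C)C(C)C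
F13 | step 4 | [5-methoxy-1-(triisopropylsilyl)-1H-indol-3-yl]zinc chloride | COc1ccc2c(c1)c([Zn]Cl)cn2[Si](C(C)C)(C(C)C)C(C)C
F14 | step 4 | 3-(4-bromo-2,3,5,6-tetramethoxyphenyl)-5-methoxy-1-(triisopropylsilyl)-1H-indole | COc1ccc2c(c1)c(cn2[Si](C(C)C)(C(C)C)C(C)C)-c1c(OC)c(OC)c(Br)c(OC)c1OC
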